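The route rests on cutting ring C'' of the 6''-aryloxyflavanone unit at O1''–C8a'' and C4''–C4a''. It exploits ring A'': the fusion carbons C8a'' and C4a'' are neighbours, C4a'' sits next to the C5'' oxygen, and with O5'' and O7'' both methyl the ring is symmetric, exactly what a 3-methoxyaryne leaves after taking up an oxygen nucleophile and then an acyl group. One fluoride-triggered operation joins a 3,5-dimethoxy-4-aryloxybenzyne to the alkoxide of an (S)-β-hydroxy ester and closes the chromanone. The aryne source is a 2-silylaryl triflate, made from a symmetric phenol, whose 4-aryloxy ring already carries the second (S)-carbinol ester, silyl-protected for a later repeat of the annulation.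

Key step: step 10

Remark: double-primed locants denote the flavanone that bears the 6''-aryloxy group (unit 2; its C2'' aryl is ring B''), unprimed locants the other flavanone (unit 1; its C2 aryl is ring B); both C2 and C2'' of the target are S.

**Route**

Step 1
Reactants: 1 syringaldehyde (4-hydroxy-3,5-dimethoxybenzaldehyde); 2 4'-fluoroacetophenone
Product: 3 4-(4-acetylphenoxy)-3,5-dimethoxybenzaldehyde
Conditions: K2CO3, DMSO, 120 °C, N2
Reagents that add atoms: none
Why: Nucleophilic aromatic substitution, in which the hindered but electron-rich phenoxide of 1 displaces fluoride para to the acetyl group of 2 through a Meisenheimer adduct, while dry carbonate in DMSO is a poor medium for aldol condensation between the two carbonyl groups.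

Step 2
Reactants: 3 4-(4-acetylphenoxy)-3,5-dimethoxybenzaldehyde
Product: 5 1-[4-(4-hydroxy-2,6-dimethoxyphenoxy)phenyl]ethanone, via aryl formate 4 (not isolated)
Conditions: mCPBA, CH2Cl2, 0 → 25 °C; Na2S2O3 wash; then K2CO3 (cat.), MeOH, 0 °C
Reagents that add atoms: mCPBA (3-chloroperoxybenzoic acid), OOC(=O)c1cccc(Cl)c1
Why: Baeyer–Villiger (Dakin-type) oxidation, in which the trioxygenated aryl group migrates in the Criegee adduct of the aldehyde much faster than the aryl methyl ketone of ring B reacts, followed by methanolysis of the aryl formate.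

Step 3
Reactants: 5 1-[4-(4-hydroxy-2,6-dimethoxyphenoxy)phenyl]ethanone
Product: 6 1-[4-(3-bromo-4-hydroxy-2,6-dimethoxyphenoxy)phenyl]ethanone
Conditions: NBS (1.0 equiv), CH2Cl2, −40 → 0 °C
Reagents that add atoms: N-bromosuccinimide, O=C1CCC(=O)N1Br
Why: Electrophilic aromatic bromination, for which the only free positions of the phenol ring are the two equivalent ones ortho to OH (each also ortho and para to a methoxy group) while ring B is deactivated by the acetyl group, so one equivalent should give the monobromide.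

Step 4
Reactants: 6 1-[4-(3-bromo-4-hydroxy-2,6-dimethoxyphenoxy)phenyl]ethanone
Product: 7 methyl 3-[4-(3-bromo-4-hydroxy-2,6-dimethoxyphenoxy)phenyl]-3-oxopropanoate
Conditions: NaH (3.5 equiv), (MeO)2CO, THF, 65 °C; then aq. HCl
Reagents that add atoms: dimethyl carbonate, COC(=O)OC
Why: Crossed Claisen condensation of the methyl ketone enolate with dimethyl carbonate, in which the sodium phenoxide is a spectator (any aryl methyl carbonate reverts under methoxide) and the product is held as its enolate until the acid quench.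

Step 5
Reactants: 7 methyl 3-[4-(3-bromo-4-hydroxy-2,6-dimethoxyphenoxy)phenyl]-3-oxopropanoate
Product: 8 methyl (3S)-3-[4-(3-bromo-4-hydroxy-2,6-dimethoxyphenoxy)phenyl]-3-hydroxypropanoate
Conditions: H2 (50 bar), [RuCl(p-cymene)((R)-BINAP)]Cl (1 mol %), MeOH, 60 °C
Reagents that add atoms: none
Why: Noyori asymmetric hydrogenation of a β-keto ester, in which ruthenium is chelated by ketone and ester and the (R)-BINAP ligand directs hydride to the face that gives the (S)-carbinol (S because aryl outranks CH2CO2Me), with the aryl bromide and phenol left alone.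

Step 6
Reactants: 8 methyl (3S)-3-[4-(3-bromo-4-hydroxy-2,6-dimethoxyphenoxy)phenyl]-3-hydroxypropanoate
Product: 12 4-{4-[(1S)-1-hydroxy-3-methoxy-3-oxopropyl]phenoxy}-3,5-dimethoxy-2-(trimethylsilyl)phenyl triflate, via bis(trimethylsilyl) ether 9 (not isolated), via lithium phenoxide 10 (not isolated), via O-silyl triflate 11 (not isolated)
Conditions: HMDS, TMSCl (cat.), THF, 65 °C, evaporate; n-BuLi (1.05 equiv), THF, −100 → −80 °C; Tf2O, −100 → −78 °C; then citric acid, MeOH, 0 °C
Reagents that add atoms: hexamethyldisilazane, C[Si](C)(C)N[Si](C)(C)C; triflic anhydride, O=S(=O)(OS(=O)(=O)C(F)(F)F)C(F)(F)F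
Why: Bromine–lithium exchange, 1,3 O→C silyl shift (retro-Brook rearrangement) and O-triflation form the usual one-pot entry to 2-silylaryl triflates, and at −100 °C the exchange should outrun addition of butyllithium to the ester (the basis of Parham cyclisations) because the transient aryllithium is consumed at once by the intramolecular silyl shift, after which mild acidic methanolysis frees only the carbinol.

Step 7
Reactants: 12 4-{4-[(1S)-1-hydroxy-3-methoxy-3-oxopropyl]phenoxy}-3,5-dimethoxy-2-(trimethylsilyl)phenyl triflate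
Product: 13 3,5-dimethoxy-4-{4-[(1S)-3-methoxy-3-oxo-1-(triisopropylsilyloxy)propyl]phenoxy}-2-(trimethylsilyl)phenyl triflate
Conditions: TIPSOTf, 2,6-lutidine, CH2Cl2, −78 → 0 °C
Reagents that add atoms: triisopropylsilyl triflate, CC(C)[Si](OS(=O)(=O)C(F)(F)F)(C(C)C)C(C)C
Why: Silylation of a secondary alcohol with a silyl triflate and a hindered pyridine base does not touch the C–Si/OTf pair, and the triisopropylsilyl ether is chosen because it must outlast fluoride in step 10.

Step 8
Reactants: 14 4'-(benzyloxy)acetophenone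
Product: 15 methyl 3-[4-(benzyloxy)phenyl]-3-oxopropanoate
Conditions: NaH (2.5 equiv), (MeO)2CO, toluene, 80 °C; then aq. HCl
Reagents that add atoms: dimethyl carbonate, COC(=O)OC
Why: Crossed Claisen condensation of the ketone enolate with dimethyl carbonate, driven by formation of the β-keto ester enolate.

Step 9
Reactants: 15 methyl 3-[4-(benzyloxy)phenyl]-3-oxopropanoate
Product: 16 methyl (3S)-3-[4-(benzyloxy)phenyl]-3-hydroxypropanoate
Conditions: H2 (50 bar), [RuCl(p-cymene)((R)-BINAP)]Cl (1 mol %), MeOH, 60 °C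
Reagents that add atoms: none
Why: Noyori asymmetric hydrogenation as in step 5, with the (R)-BINAP ligand setting the (S)-carbinol and the homogeneous ruthenium catalyst leaving the benzyl ether intact.

Step 10
Reactants: 13 3,5-dimethoxy-4-{4-[(1S)-3-methoxy-3-oxo-1-(triisopropylsilyloxy)propyl]phenoxy}-2-(trimethylsilyl)phenyl triflate; 16 methyl (3S)-3-[4-(benzyloxy)phenyl]-3-hydroxypropanoate
Product: 19 methyl (3S)-3-[4-({(2S)-2-[4-(benzyloxy)phenyl]-5,7-dimethoxy-4-oxochroman-6-yl}oxy)phenyl]-3-(triisopropylsilyloxy)propanoate, via silyl ether 17 (not isolated), via aryne 18 (not isolated)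
Conditions: 16 (1.3 equiv), HMDS, TMSCl (cat.), THF, 65 °C, evaporate; then 13, CsF, 18-crown-6 (cat.), THF, 0 → 25 °C; pH 7 buffer, 0 °C
Reagents that add atoms: none
Why: Proposed new method: fluoride (and then the liberated alkoxide or methoxide) removes the aryl SiMe3 group of 13 with loss of triflate to give aryne 18 and unmasks the cesium alkoxide of 17; the alkoxide adds to the aryne carbon remote from the flanking methoxy group (future C8a''), the aryl anion so placed at C4a'' attacks the ester carbonyl, and methoxide leaves and is trapped as MeOSiMe3 by the next molecule of 17. The closest known reaction type is the fluoride-induced annulation of arynes with salicylate esters to xanthones (phenoxide addition, then acyl capture), extended here from a phenoxide to a secondary alkoxide. Ring C'' closes by 6-exo-trig attack of the C4a'' anion on the ester after the intermolecular O1''–C8a'' bond formation. No stereocentre is created: C2'' comes from 16 with its C–O bond untouched, so S is retained. Regioselectivity is secured by the C5'' methoxy group, which distorts the aryne and stabilises the adjacent carbanion, and by the symmetry of the parent phenol, which removes any 6- versus 8-aryloxy question. Acyl capture ahead of protonation, and silence of the ring-B carbinol of 13, are secured by using 16 as its proton-free O-SiMe3 ether in THF (no acidic C–H) while the carbinol of 13 carries the fluoride-resistant Si(i-Pr)3 group.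

Step 11
Reactants: 19 methyl (3S)-3-[4-({(2S)-2-[4-(benzyloxy)phenyl]-5,7-dimethoxy-4-oxochroman-6-yl}oxy)phenyl]-3-(triisopropylsilyloxy)propanoate
Product: 20 methyl (3S)-3-[4-({(2S)-2-[4-(benzyloxy)phenyl]-5,7-dimethoxy-4-oxochroman-6-yl}oxy)phenyl]-3-hydroxypropanoate
Conditions: HF·pyridine, pyridine, THF, 0 → 25 °C
Reagents that add atoms: none
Why: Cleavage of a silyl ether by buffered hydrogen fluoride, chosen over basic fluoride so that neither ring C'' (retro-oxa-Michael opening) nor the β-hydroxy ester (retro-aldol, elimination) meets base.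

Step 12
Reactants: 21 3,5-dimethoxyphenol
Product: 22 3,5-dimethoxyphenyl N-isopropylcarbamate
Conditions: i-PrNCO, Et3N (cat.), CH2Cl2, 25 °C
Reagents that add atoms: isopropyl isocyanate, CC(C)N=C=O
Why: Addition of the phenol to an isocyanate gives the carbamate that serves as directing group in step 13.

Step 13
Reactants: 22 3,5-dimethoxyphenyl N-isopropylcarbamate
Product: 25 3,5-dimethoxy-2-(trimethylsilyl)phenyl N-isopropylcarbamate, via N-silyl carbamate 23 (not isolated), via C-silylated N-silyl carbamate 24 (not isolated)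
Conditions: TBSOTf, TMEDA, Et2O, 0 → 25 °C; n-BuLi, TMEDA, −78 °C; TMSCl, −78 → 25 °C; aq. NaHSO4
Reagents that add atoms: chlorotrimethylsilane, C[Si](C)(C)Cl
Why: Directed ortho-metalation, in which the N-silylated carbamate and the C3 methoxy group together direct lithiation to C2, TMSCl quenches the aryllithium, and the N-silyl group is lost on acidic work-up.

Step 14
Reactants: 25 3,5-dimethoxy-2-(trimethylsilyl)phenyl N-isopropylcarbamate
Product: 27 3,5-dimethoxy-2-(trimethylsilyl)phenyl triflate, via silylphenol 26 (not isolated)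
Conditions: DBU, Et2NH, MeCN, 40 °C; then PhNTf2, 25 °C
Reagents that add atoms: N-phenylbis(trifluoromethanesulfonimide), O=S(=O)(N(c1ccccc1)S(=O)(=O)C(F)(F)F)C(F)(F)F
Why: Base-induced E1cB cleavage of the N–H carbamate (the isocyanate is scavenged by diethylamine) frees the phenoxide, which is triflated in the same flask.

Step 15
Reactants: 20 methyl (3S)-3-[4-({(2S)-2-[4-(benzyloxy)phenyl]-5,7-dimethoxy-4-oxochroman-6-yl}oxy)phenyl]-3-hydroxypropanoate; 27 3,5-dimethoxy-2-(trimethylsilyl)phenyl triflate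
Product: 30 (2S)-2-[4-({(2S)-2-[4-(benzyloxy)phenyl]-5,7-dimethoxy-4-oxochroman-6-yl}oxy)phenyl]-5,7-dimethoxychroman-4-one, via silyl ether 28 (not isolated), via aryne 29 (not isolated)
Conditions: 20, HMDS, TMSCl (cat.), THF, 65 °C, evaporate; then 27 (1.3 equiv), CsF, 18-crown-6 (cat.), THF, 0 → 25 °C; pH 7 buffer, 0 °C
Reagents that add atoms: none
Why: Proposed new method: the sequence of step 10 is repeated (alkoxide addition to the aryne carbon remote from its flanking methoxy group, then 6-exo-trig acyl capture by the C4a anion, with methoxide trapped as MeOSiMe3), the closest known type again being the aryne–salicylate annulation to xanthones; S at C2 is carried over from the carbinol of 20, whose C–O bond is not broken, and the proton-free, methoxide-scavenging medium should spare ring C''.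

Step 16
Reactants: 30 (2S)-2-[4-({(2S)-2-[4-(benzyloxy)phenyl]-5,7-dimethoxy-4-oxochroman-6-yl}oxy)phenyl]-5,7-dimethoxychroman-4-one
Product: 31 7,7''-di-O-methyltetrahydrohinokiflavone, (2S)-5-hydroxy-2-[4-({(2S)-5-hydroxy-2-(4-hydroxyphenyl)-7-methoxy-4-oxochroman-6-yl}oxy)phenyl]-7-methoxychroman-4-one
Conditions: BCl3, C6HMe5, CH2Cl2, −78 → 0 °C; then aq. NaHCO3
Reagents that add atoms: none
Why: Lewis-acid ether cleavage, in which BCl3 chelated between each C4 carbonyl and its peri oxygen removes only the O5 and O5'' methyl groups and cleaves the benzyl ether (cation trapped by pentamethylbenzene), while at low temperature the O7 and O7'' methyl groups, the diaryl ether and both C2 centres should stay intact.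

**Compound list**

1 | syringaldehyde (4-hydroxy-3,5-dimethoxybenzaldehyde) | COc1cc(C=O)cc(OC)c1O | starting material
2 | 4'-fluoroacetophenone | CC(=O)c1ccc(F)cc1 | starting material
3 | 4-(4-acetylphenoxy)-3,5-dimethoxybenzaldehyde | COc1cc(C=O)cc(OC)c1Oc1ccc(C(C)=O)cc1 | intermediate
4 | 4-(4-acetylphenoxy)-3,5-dimethoxyphenyl formate | COc1cc(OC=O)cc(OC)c1Oc1ccc(C(C)=O)cc1 | intermediate
5 | 1-[4-(4-hydroxy-2,6-dimethoxyphenoxy)phenyl]ethanone | COc1cc(O)cc(OC)c1Oc1ccc(C(C)=O)cc1 | intermediate
6 | 1-[4-(3-bromo-4-hydroxy-2,6-dimethoxyphenoxy)phenyl]ethanone | COc1cc(O)c(Br)c(OC)c1Oc1ccc(C(C)=O)cc1 | intermediate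
7 | methyl 3-[4-(3-bromo-4-hydroxy-2,6-dimethoxyphenoxy)phenyl]-3-oxopropanoate | COc1cc(O)c(Br)c(OC)c1Oc1ccc(C(=O)CC(=O)OC)cc1 | intermediate
8 | methyl (3S)-3-[4-(3-bromo-4-hydroxy-2,6-dimethoxyphenoxy)phenyl]-3-hydroxypropanoate | COc1cc(O)c(Br)c(OC)c1Oc1ccc([C@H](CC(=O)OC)O)cc1 | intermediate
9 | methyl (3S)-3-{4-[3-bromo-2,6-dimethoxy-4-(trimethylsilyloxy)phenoxy]phenyl}-3-(trimethylsilyloxy)propanoate | COc1cc(O[Si](C)(C)C)c(Br)c(OC)c1Oc1ccc([C@H](CC(=O)OC)O[Si](C)(C)C)cc1 | intermediate
10 | lithium 3,5-dimethoxy-4-{4-[(1S)-3-methoxy-3-oxo-1-(trimethylsilyloxy)propyl]phenoxy}-2-(trimethylsilyl)phenolate | [Li+].COc1cc([O-])c([Si](C)(C)C)c(OC)c1Oc1ccc([C@H](CC(=O)OC)O[Si](C)(C)C)cc1 | intermediate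
11 | 3,5-dimethoxy-4-{4-[(1S)-3-methoxy-3-oxo-1-(trimethylsilyloxy)propyl]phenoxy}-2-(trimethylsilyl)phenyl triflate | COc1cc(OS(=O)(=O)C(F)(F)F)c([Si](C)(C)C)c(OC)c1Oc1ccc([C@H](CC(=O)OC)O[Si](C)(C)C)cc1 | intermediate
12 | 4-{4-[(1S)-1-hydroxy-3-methoxy-3-oxopropyl]phenoxy}-3,5-dimethoxy-2-(trimethylsilyl)phenyl triflate | COc1cc(OS(=O)(=O)C(F)(F)F)c([Si](C)(C)C)c(OC)c1Oc1ccc([C@H](CC(=O)OC)O)cc1 | intermediate
13 | 3,5-dimethoxy-4-{4-[(1S)-3-methoxy-3-oxo-1-(triisopropylsilyloxy)propyl]phenoxy}-2-(trimethylsilyl)phenyl triflate | COc1cc(OS(=O)(=O)C(F)(F)F)c([Si](C)(C)C)c(OC)c1Oc1ccc([C@H](CC(=O)OC)O[Si](C(C)C)(C(C)C)C(C)C)cc1 | intermediate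
14 | 4'-(benzyloxy)acetophenone | CC(=O)c1ccc(OCc2ccccc2)cc1 | starting material
15 | methyl 3-[4-(benzyloxy)phenyl]-3-oxopropanoate | COC(=O)CC(=O)c1ccc(OCc2ccccc2)cc1 | intermediate
16 | methyl (3S)-3-[4-(benzyloxy)phenyl]-3-hydroxypropanoate | COC(=O)C[C@H](O)c1ccc(OCc2ccccc2)cc1 | intermediate
17 | methyl (3S)-3-[4-(benzyloxy)phenyl]-3-(trimethylsilyloxy)propanoate | COC(=O)C[C@H](O[Si](C)(C)C)c1ccc(OCc2ccccc2)cc1 | intermediate
18 | 3,5-dimethoxy-4-{4-[(1S)-3-methoxy-3-oxo-1-(triisopropylsilyloxy)propyl]phenoxy}benzyne (1,2-didehydrobenzene) | COC1=CC#CC(OC)=C1Oc2ccc([C@H](CC(=O)OC)O[Si](C(C)C)(C(C)C)C(C)C)cc2 | intermediate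
19 | methyl (3S)-3-[4-({(2S)-2-[4-(benzyloxy)phenyl]-5,7-dimethoxy-4-oxochroman-6-yl}oxy)phenyl]-3-(triisopropylsilyloxy)propanoate | COc1cc2c(c(OC)c1Oc1ccc([C@H](CC(=O)OC)O[Si](C(C)C)(C(C)C)C(C)C)cc1)C(=O)C[C@@H](c1ccc(OCc3ccccc3)cc1)O2 | intermediate
20 | methyl (3S)-3-[4-({(2S)-2-[4-(benzyloxy)phenyl]-5,7-dimethoxy-4-oxochroman-6-yl}oxy)phenyl]-3-hydroxypropanoate | COc1cc2c(c(OC)c1Oc1ccc([C@H](CC(=O)OC)O)cc1)C(=O)C[C@@H](c1ccc(OCc3ccccc3)cc1)O2 | intermediate
21 | 3,5-dimethoxyphenol | COc1cc(O)cc(OC)c1 | starting material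
22 | 3,5-dimethoxyphenyl N-isopropylcarbamate | COc1cc(OC)cc(OC(=O)NC(C)C)c1 | intermediate
23 | 3,5-dimethoxyphenyl N-(tert-butyldimethylsilyl)-N-isopropylcarbamate | COc1cc(OC)cc(OC(=O)N(C(C)C)[Si](C)(C)C(C)(C)C)c1 | intermediate
24 | 3,5-dimethoxy-2-(trimethylsilyl)phenyl N-(tert-butyldimethylsilyl)-N-isopropylcarbamate | COc1cc(OC)c([Si](C)(C)C)c(OC(=O)N(C(C)C)[Si](C)(C)C(C)(C)C)c1 | intermediate
25 | 3,5-dimethoxy-2-(trimethylsilyl)phenyl N-isopropylcarbamate | COc1cc(OC)c([Si](C)(C)C)c(OC(=O)NC(C)C)c1 | intermediate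
26 | 3,5-dimethoxy-2-(trimethylsilyl)phenol | COc1cc(O)c([Si](C)(C)C)c(OC)c1 | intermediate
27 | 3,5-dimethoxy-2-(trimethylsilyl)phenyl triflate | COc1cc(OS(=O)(=O)C(F)(F)F)c([Si](C)(C)C)c(OC)c1 | intermediate
28 | methyl (3S)-3-[4-({(2S)-2-[4-(benzyloxy)phenyl]-5,7-dimethoxy-4-oxochroman-6-yl}oxy)phenyl]-3-(trimethylsilyloxy)propanoate | COc1cc2c(c(OC)c1Oc1ccc([C@H](CC(=O)OC)O[Si](C)(C)C)cc1)C(=O)C[C@@H](c1ccc(OCc3ccccc3)cc1)O2 | intermediate
29 | 3,5-dimethoxybenzyne (1,2-didehydro-3,5-dimethoxybenzene) | COC1=CC(OC)=CC#C1 | intermediate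
30 | (2S)-2-[4-({(2S)-2-[4-(benzyloxy)phenyl]-5,7-dimethoxy-4-oxochroman-6-yl}oxy)phenyl]-5,7-dimethoxychroman-4-one | COc1cc(OC)c2c(c1)O[C@H](c1ccc(Oc3c(OC)cc4c(c3OC)C(=O)C[C@@H](c3ccc(OCc5ccccc5)cc3)O4)cc1)CC2=O | intermediate
31 | 7,7''-di-O-methyltetrahydrohinokiflavone, (2S)-5-hydroxy-2-[4-({(2S)-5-hydroxy-2-(4-hydroxyphenyl)-7-methoxy-4-oxochroman-6-yl}oxy)phenyl]-7-methoxychroman-4-one | COc1cc(O)c2c(c1)O[C@H](c1ccc(Oc3c(OC)cc4c(c3O)C(=O)C[C@@H](c3ccc(O)cc3)O4)cc1)CC2=O | target

**Step count and risk**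

Total steps: 16. Longest linear sequence: 11 (steps 1–7, 10, 11, 15, 16).

Steps most likely to fail:

1. Step 10. The aryl anion formed after alkoxide addition may be quenched by proton transfer (from an ester α-CH2 or traces of water) before it reaches the ester carbonyl, or the free cesium alkoxide may undergo retro-aldol cleavage or elimination before it meets the aryne. The fallback uses known reaction types only, sets out from 16 (with 13) and returns at 19. Compound 16 is transesterified with allyl alcohol (Ti(OiPr)4 cat., 80 °C) to allyl (3S)-3-[4-(benzyloxy)phenyl]-3-hydroxypropanoate F1. F1, as the free alcohol and in excess, is combined with 13 and CsF in MeCN. This is the established O–H insertion of an aryne into an alcohol, in which the aryl anion is protonated, and it should give aryl ether F2 with oxygen on the carbon remote from the methoxy group. Pd(PPh3)4 with morpholine removes the allyl group, leaving the methyl ester and the silyl and benzyl ethers, to give carboxylic acid F3. Intramolecular Friedel–Crafts acylation (TFAA, CH2Cl2, 0 °C) onto the trioxygenated ring, whose two positions ortho to the new ether oxygen are equivalent, then closes ring C'' and gives 19.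

2. Step 15. The same proton transfer to the aryl anion may occur, or base may open ring C'' of the flavanone already present (retro-oxa-Michael) with loss of configuration at C2''. The fallback uses known reaction types only, sets out from 20 (with 27) and returns at 30. Compound 20 as the free alcohol, 27 and CsF in MeCN should give, by aryne O–H insertion, 3,5-dimethoxyphenyl ether F4. Me3SnOH (1,2-dichloroethane, 70 °C) cleaves the methyl ester under near-neutral conditions to carboxylic acid F5. TFAA-mediated Friedel–Crafts acylation at C2/C6 of the 3,5-dimethoxyphenoxy ring (equivalent, and the only positions from which a six-membered ring can form) closes ring C and gives 30.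

3. Step 6. Butyllithium or the aryllithium may add to the methyl ester, or the ester may be enolised with loss of silyloxide, before the silyl shift takes place. The fallback moves the silyl shift to a stage with no ester, sets out from 6 and returns at 12. The acetyl group of 6 is ketalised (ethylene glycol, TsOH, toluene, water removal) to dioxolane F6, and HMDS converts it into aryl trimethylsilyl ether F7. n-BuLi at −78 °C effects exchange and the silyl shift, and aqueous work-up gives 2-silylphenol ketal F8. PPTS in wet acetone frees silylphenol ketone F9. Claisen condensation (NaH, dimethyl carbonate, phenoxide as spectator as in step 4) gives β-keto ester F10, and hydrogenation as in step 5 gives (S)-hydroxy ester F11. PhNTf2 with Et3N triflates the phenol selectively in the presence of the secondary alcohol and gives 12.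

**Further compounds**

F1 | step 10 | allyl (3S)-3-[4-(benzyloxy)phenyl]-3-hydroxypropanoate | C=CCOC(=O)C[C@H](O)c1ccc(OCc2ccccc2)cc1
F2 | step 10 | allyl (3S)-3-[4-(benzyloxy)phenyl]-3-(3,5-dimethoxy-4-{4-[(1S)-3-methoxy-3-oxo-1-(triisopropylsilyloxy)propyl]phenoxy}phenoxy)propanoate | C=CCOC(=O)C[C@H](Oc1cc(OC)c(Oc2ccc([C@H](CC(=O)OC)O[Si](C(C)C)(C(C)C)C(C)C)cc2)c(OC)c1)c1ccc(OCc2ccccc2)cc1
F3 | step 10 | (3S)-3-[4-(benzyloxy)phenyl]-3-(3,5-dimethoxy-4-{4-[(1S)-3-methoxy-3-oxo-1-(triisopropylsilyloxy)propyl]phenoxy}phenoxy)propanoic acid | OC(=O)C[C@H](Oc1cc(OC)c(Oc2ccc([C@H](CC(=O)OC)O[Si](C(C)C)(C(C)C)C(C)C)cc2)c(OC)c1)c1ccc(OCc2ccccc2)cc1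
F4 | step 15 | methyl (3S)-3-[4-({(2S)-2-[4-(benzyloxy)phenyl]-5,7-dimethoxy-4-oxochroman-6-yl}oxy)phenyl]-3-(3,5-dimethoxyphenoxy)propanoate | COc1cc2c(c(OC)c1Oc1ccc([C@H](CC(=O)OC)Oc3cc(OC)cc(OC)c3)cc1)C(=O)C[C@@H](c1ccc(OCc3ccccc3)cc1)O2
F5 | step 15 | (3S)-3-[4-({(2S)-2-[4-(benzyloxy)phenyl]-5,7-dimethoxy-4-oxochroman-6-yl}oxy)phenyl]-3-(3,5-dimethoxyphenoxy)propanoic acid | COc1cc2c(c(OC)c1Oc1ccc([C@H](CC(=O)O)Oc3cc(OC)cc(OC)c3)cc1)C(=O)C[C@@H](c1ccc(OCc3ccccc3)cc1)O2
F6 | step 6 | 2-bromo-3,5-dimethoxy-4-[4-(2-methyl-1,3-dioxolan-2-yl)phenoxy]phenol | COc1cc(O)c(Br)c(OC)c1Oc1ccc(C2(C)OCCO2)cc1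
F7 | step 6 | 2-{4-[3-bromo-2,6-dimethoxy-4-(trimethylsilyloxy)phenoxy]phenyl}-2-methyl-1,3-dioxolane | COc1cc(O[Si](C)(C)C)c(Br)c(OC)c1Oc1ccc(C2(C)OCCO2)cc1
F8 | step 6 | 3,5-dimethoxy-4-[4-(2-methyl-1,3-dioxolan-2-yl)phenoxy]-2-(trimethylsilyl)phenol | COc1cc(O)c([Si](C)(C)C)c(OC)c1Oc1ccc(C2(C)OCCO2)cc1
F9 | step 6 | 1-{4-[4-hydroxy-2,6-dimethoxy-3-(trimethylsilyl)phenoxy]phenyl}ethanone | COc1cc(O)c([Si](C)(C)C)c(OC)c1Oc1ccc(C(C)=O)cc1
F10 | step 6 | methyl 3-{4-[4-hydroxy-2,6-dimethoxy-3-(trimethylsilyl)phenoxy]phenyl}-3-oxopropanoate | COc1cc(O)c([Si](C)(C)C)c(OC)c1Oc1ccc(C(=O)CC(=O)OC)cc1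
F11 | step 6 | methyl (3S)-3-hydroxy-3-{4-[4-hydroxy-2,6-dimethoxy-3-(trimethylsilyl)phenoxy]phenyl}propanoate | COc1cc(O)c([Si](C)(C)C)c(OC)c1Oc1ccc([C@H](CC(=O)OC)O)cc1
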